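## Retrosynthetic overview

1. Ring labels: A is the phloroglucinol-type benzene ring. C is the pyranone ring of the flavanone (stereocenter C2). B is the second benzene ring. D is the gem-dimethylpyranone ring fused to B (atoms O1, C2, C3, C4, C4a, C8a); ring B also holds C6 and the C8 hydroxyl.
2. Disconnection 1: the three O-benzyl groups come off last. Before that, the bond C2 (ring C)–C6 (ring B) is made by enantioselective rhodium-catalysed 1,4-addition of a ring B/D boronic acid to 5,7-bis(benzyloxy)chromone, which sets the only stereocenter late and without base.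
3. Disconnection 2 (key): ring D is dissolved in one operation at O1–C2, C3–C4 and C4–C4a. This gives a 2-iodophenol, carbon monoxide and an isobutenylboronate (carbonylative coupling, then ring closure by oxa-Michael addition).
4. Enabling feature: O1 sits on C8a, ortho to C4a, which bears the C4 ketone, and the quaternary C2 lies β to that ketone. O1–C2 is therefore the bond of a 6-endo addition of the ring B phenoxide to an aryl 2-methylprop-1-enyl ketone. The two methyl groups on C2 favour closure and remove any stereochemical issue.
5. Order of ring formation: ring D on ring B (step 3), ring C on ring A (step 7), union of the two halves (step 8).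

Key step: step 3

Assumption: the (S)-configured biaryl bisphosphine is taken to give the (2S)-flavanone, following the sense known for (S)-biaryl bisphosphine–rhodium catalysts on cyclic enones (O1 of the chromone takes the place of C4 of cyclohexenone, which leaves the descriptor unchanged). If the sense proved opposite, the (R)-ligand would be used.

Assumption: compounds 1, 4 and 9 are taken as catalogue chemicals.

## Route

Step 1
Reactants: 1 2-(benzyloxy)phenol
Product: 2 2-(benzyloxy)-4-bromophenol
Conditions: NBS (1.0 equiv), MeCN, 0 °C to rt
Reagents that add atoms: N-bromosuccinimide, O=C1CCC(=O)N1Br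
Why: Electrophilic aromatic bromination, in which the free hydroxyl group is the strongest donor and NBS in acetonitrile attacks para to it, so that the bromine blocks this position for step 2 and serves as the handle for step 4.

Step 2
Reactants: 2 2-(benzyloxy)-4-bromophenol
Product: 3 2-(benzyloxy)-4-bromo-6-iodophenol
Conditions: NIS (1.05 equiv), TsOH·H2O (10 mol%), MeCN, rt
Reagents that add atoms: N-iodosuccinimide, O=C1CCC(=O)N1I
Why: Electrophilic aromatic iodination with acid-activated NIS, which should go to the only position left ortho to the hydroxyl group because the para position carries bromine and the other ortho position carries the benzyloxy group.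

Step 3
Reactants: 3 2-(benzyloxy)-4-bromo-6-iodophenol; 4 4,4,5,5-tetramethyl-2-(2-methylprop-1-en-1-yl)-1,3,2-dioxaborolane
Product: 6 8-(benzyloxy)-6-bromo-2,2-dimethylchroman-4-one, via senecioyl phenol 5 (not isolated)
Conditions: CO (1 atm), PdCl2(PPh3)2 (5 mol%), K2CO3 (3 equiv), H2O (3 equiv), 4 (1.2 equiv), anisole, 80 °C
Reagents that add atoms: carbon monoxide, [C-]#[O+]
Why: Proposed new method: zerovalent palladium should insert into the carbon–iodine bond of 3, CO insertion gives an aroylpalladium species, the isobutenyl group is handed over from boron (helped by the neighbouring phenoxide as an internal oxygen ligand on palladium) and reductive elimination releases the o-hydroxyaryl 2-methylprop-1-enyl ketone 5, whose potassium phenoxide adds to the β,β-dimethyl terminus of the enone and so forms the O1–C2 bond of ring D. The closest known reaction types are the carbonylative Suzuki–Miyaura ketone synthesis, the palladium-catalysed carbonylative annulations of 2-iodophenols with alkynes or allenes to chromones and 3-methylenechromanones, and the base-induced closure of o-hydroxyaryl 2-methylprop-1-enyl ketones to 2,2-dimethylchroman-4-ones; new is their union with an alkenylboron partner in one flask. Ring D closes in the 6-endo-trig mode, favoured by the gem-dimethyl effect and by the vinylogous ester conjugation gained in the product. No stereocenter is formed, because C2 of ring D carries two identical methyl groups. The step needs carbon–iodine over carbon–bromine selectivity, which the weaker bond, the poorly donating CO/PPh3-ligated palladium and the para-phenoxide that deactivates the bromide should secure, and it needs CO insertion ahead of transmetalation, which the electron-rich arylpalladium, the CO atmosphere and the weakly polar solvent should secure. Intermolecular O-acylation of the phenoxide is held back by its two ortho substituents, and two C–C bonds, one C–O bond and a whole ring arise from a flat iodophenol, CO and a four-carbon boronate.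

Step 4
Reactants: 6 8-(benzyloxy)-6-bromo-2,2-dimethylchroman-4-one
Product: 7 8-(benzyloxy)-2,2-dimethyl-6-(4,4,5,5-tetramethyl-1,3,2-dioxaborolan-2-yl)chroman-4-one
Conditions: B2pin2 (1.2 equiv), PdCl2(dppf) (3 mol%), KOAc (3 equiv), 1,4-dioxane, 90 °C
Reagents that add atoms: bis(pinacolato)diboron, CC1(C)OB(OC1(C)C)B2OC(C)(C)C(C)(C)O2
Why: Miyaura borylation of an unhindered aryl bromide, in which the weak base KOAc should leave the chromanone, its enolisable position and the benzyl ether untouched.

Step 5
Reactants: 7 8-(benzyloxy)-2,2-dimethyl-6-(4,4,5,5-tetramethyl-1,3,2-dioxaborolan-2-yl)chroman-4-one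
Product: 8 [8-(benzyloxy)-2,2-dimethyl-4-oxochroman-6-yl]boronic acid
Conditions: NaIO4 (3 equiv), NH4OAc (3 equiv), acetone/H2O, rt
Reagents that add atoms: water, O
Why: Hydrolysis of the pinacol ester driven by periodate glycol cleavage of the released diol, which gives the free boronic acid that transmetalates to rhodium without added base.

Step 6
Reactants: 9 2',4',6'-trihydroxyacetophenone
Product: 10 1-[2,4-bis(benzyloxy)-6-hydroxyphenyl]ethan-1-one
Conditions: BnBr (2.05 equiv), K2CO3 (2.2 equiv), DMF, rt to 50 °C
Reagents that add atoms: benzyl bromide, BrCc1ccccc1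
Why: Williamson ether synthesis that should stop at the dibenzyl ether, because the last hydroxyl group is hydrogen-bonded to the acetyl carbonyl and is much less nucleophilic.

Step 7
Reactants: 10 1-[2,4-bis(benzyloxy)-6-hydroxyphenyl]ethan-1-one
Product: 12 5,7-bis(benzyloxy)-4H-chromen-4-one, via enaminone 11 (not isolated)
Conditions: DMF-DMA (2 equiv), toluene, 100 °C; concentrate; AcOH, 100 °C
Reagents that add atoms: N,N-dimethylformamide dimethyl acetal, COC(OC)N(C)C
Why: Enaminone chromone synthesis, in which condensation of the methyl ketone with the amide acetal is followed by acid-induced 6-endo addition of the free phenol and elimination of the amine, closing ring C at the chromone level.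

Step 8
Reactants: 8 [8-(benzyloxy)-2,2-dimethyl-4-oxochroman-6-yl]boronic acid; 12 5,7-bis(benzyloxy)-4H-chromen-4-one
Product: 13 (2S)-5,7-bis(benzyloxy)-2-[8-(benzyloxy)-2,2-dimethyl-4-oxochroman-6-yl]chroman-4-one
Conditions: [Rh(OH)(cod)]2 (1.5 mol%), (S)-MeO-F12-BIPHEP [(S)-6,6'-dimethoxy-2,2'-bis[bis(3,4,5-trifluorophenyl)phosphino]-1,1'-biphenyl] (3.3 mol%), 8 (1.5 equiv), CH2Cl2/H2O, rt
Reagents that add atoms: none
Why: Hayashi–Miyaura asymmetric 1,4-addition, a reaction type established for chromones, in which the arylrhodium species formed from 8 adds across C2=C3 of 12 on the enone face left open by the (S)-bisphosphine and so sets C2 as (S), water protonates the oxa-π-allylrhodium, and the base-free medium at room temperature should prevent retro-oxa-Michael racemisation and a second addition to the new ketone.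

Step 9
Reactants: 13 (2S)-5,7-bis(benzyloxy)-2-[8-(benzyloxy)-2,2-dimethyl-4-oxochroman-6-yl]chroman-4-one
Product: 14 (2S)-5,7-dihydroxy-2-(8-hydroxy-2,2-dimethyl-4-oxochroman-6-yl)chroman-4-one (CNP0303522.1)
Conditions: H2 (1 atm), 10% Pd/C, EtOAc/MeOH, rt
Reagents that add atoms: none
Why: Catalytic hydrogenolysis of the three aryl benzyl ethers under neutral conditions, which should leave both aryl ketones, ring D and the base-sensitive C2 stereocenter untouched if the reaction is stopped at full debenzylation.

## Compound list

1 | 2-(benzyloxy)phenol | Oc1ccccc1OCc1ccccc1 | starting material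
2 | 2-(benzyloxy)-4-bromophenol | Oc1ccc(Br)cc1OCc1ccccc1 | intermediate
3 | 2-(benzyloxy)-4-bromo-6-iodophenol | Oc1c(I)cc(Br)cc1OCc1ccccc1 | intermediate
4 | 4,4,5,5-tetramethyl-2-(2-methylprop-1-en-1-yl)-1,3,2-dioxaborolane | CC(C)=CB1OC(C)(C)C(C)(C)O1 | starting material
5 | 1-[3-(benzyloxy)-5-bromo-2-hydroxyphenyl]-3-methylbut-2-en-1-one | CC(C)=CC(=O)c1cc(Br)cc(OCc2ccccc2)c1O | intermediate
6 | 8-(benzyloxy)-6-bromo-2,2-dimethylchroman-4-one | CC1(C)CC(=O)c2cc(Br)cc(OCc3ccccc3)c2O1 | intermediate
7 | 8-(benzyloxy)-2,2-dimethyl-6-(4,4,5,5-tetramethyl-1,3,2-dioxaborolan-2-yl)chroman-4-one | CC1(C)CC(=O)c2cc(B3OC(C)(C)C(C)(C)O3)cc(OCc3ccccc3)c2O1 | intermediate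
8 | [8-(benzyloxy)-2,2-dimethyl-4-oxochroman-6-yl]boronic acid | CC1(C)CC(=O)c2cc(B(O)O)cc(OCc3ccccc3)c2O1 | intermediate
9 | 2',4',6'-trihydroxyacetophenone | CC(=O)c1c(O)cc(O)cc1O | starting material
10 | 1-[2,4-bis(benzyloxy)-6-hydroxyphenyl]ethan-1-one | CC(=O)c1c(O)cc(OCc2ccccc2)cc1OCc1ccccc1 | intermediate
11 | (E)-1-[2,4-bis(benzyloxy)-6-hydroxyphenyl]-3-(dimethylamino)prop-2-en-1-one | CN(C)/C=C/C(=O)c1c(O)cc(OCc2ccccc2)cc1OCc1ccccc1 | intermediate
12 | 5,7-bis(benzyloxy)-4H-chromen-4-one | O=c1ccoc2cc(OCc3ccccc3)cc(OCc3ccccc3)c12 | intermediate
13 | (2S)-5,7-bis(benzyloxy)-2-[8-(benzyloxy)-2,2-dimethyl-4-oxochroman-6-yl]chroman-4-one | CC1(C)CC(=O)c2cc([C@@H]3CC(=O)c4c(OCc5ccccc5)cc(OCc5ccccc5)cc4O3)cc(OCc3ccccc3)c2O1 | intermediate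
14 | (2S)-5,7-dihydroxy-2-(8-hydroxy-2,2-dimethyl-4-oxochroman-6-yl)chroman-4-one | CC1(C)CC(=O)c2cc([C@@H]3CC(=O)c4c(O)cc(O)cc4O3)cc(O)c2O1 | target

## Step count and risks

Total step count: 9. Longest linear sequence: 7 steps (1, 2, 3, 4, 5, 8, 9).

**Step 3 (carbonylative annulation).**
- What may go wrong: transmetalation may run ahead of CO insertion (direct coupling). The aroylpalladium species may be captured by water or by a second phenoxide. Palladium may slowly insert into the carbon–bromine bond, or the cycle may stall at a phenoxide-chelated acylpalladium.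
- Fallback (known chemistry, no CO and no palladium): it sets out from 3 and comes back at 6. Compound 3 is O-acylated with 3-methylbut-2-enoyl chloride (K2CO3, acetone) to 2-(benzyloxy)-4-bromo-6-iodophenyl 3-methylbut-2-enoate F1. Iodine–magnesium exchange with iPrMgCl·LiCl (THF, −40 °C) followed by warming should trigger the anionic Fries-type 1,3-shift of the acyl group from oxygen to the metalated carbon, which gives the phenoxide of 5. K2CO3 in MeOH then closes 5 to 6 by the same oxa-Michael addition.

**Step 8 (asymmetric 1,4-addition).**
- What may go wrong: carbometalation of the chromone may be slow because of shielding by the peri 5-benzyloxy group. Protodeboronation may outrun addition, a second addition to the flavanone carbonyl may occur, or facial selectivity may be insufficient.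

**Step 9 (global debenzylation).**
- What may go wrong: reductive cleavage of the benzylic C2–O1 bond of ring C, over-reduction of an aryl ketone, or incomplete loss of the hindered 5-O-benzyl group.
- Fallback: the reductive method is replaced by a non-reductive, Lewis-acid-mediated benzyl cation transfer; it sets out from 13 and comes back at 14. BCl3 with pentamethylbenzene as cation scavenger (CH2Cl2, −78 °C) is followed by a mildly acidic quench that avoids base. No compound outside the list is made (F0).

## Further compounds

F1 | step 3 | 2-(benzyloxy)-4-bromo-6-iodophenyl 3-methylbut-2-enoate | CC(C)=CC(=O)Oc1c(I)cc(Br)cc1OCc1ccccc1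
F0 | step 9 | none | none
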